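## The problem

The target is a 2H-chromene (ring O1–C2–C3=C4–C4a–C8a) fused to a benzene ring that is substituted everywhere except C7: hydroquinone hydroxyls at C5 and C8, the ring oxygen at C8a and a cinnamoyl group at C6. The only stereocentre, C2 (S), is fully substituted (O1, CH3, C3, C1′H2). Nothing else in the molecule can relay to it, and its CH3 and CH2R groups are close in size. The usual closure of this ring, the oxa-6π-electrocyclisation of an o-quinone-methide dienone, runs through a planar achiral intermediate and gives the racemate. Any later opening of the pyran ring (for example a retro-oxa-Michael reaction through a carbonyl group in the side chain) would erase C2 again. The side chain ends in an E-allylic tertiary alcohol that ionises with acid, and making it from a prenyl terminus by ene oxidation is not regioselective. The 2′-hydroxychalcone cyclises to a flavanone under acid or base, the hydroquinone is air-sensitive in base, and three different C=C bonds have to be told apart.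

The feature that the plan uses: C2 carries both a vinyl unit (C3=C4) and a CH2 bound to an sp2 carbon (C1′–C2′). The array C4=C3–C2–C1′–C2′ is therefore the γ,δ-unsaturated carbonyl pattern of a Claisen rearrangement with C2 as the bond-forming allyl terminus. Because C2 also bears O1, the substrate of that rearrangement is an aryl enol ether, which a phenol and an ynone give in one step.

## Retrosynthesis

**21 ⇐ 19 (via 20).** The two O–H bonds at C5 and C8 are traced back to methyl ethers. A para-dimethoxyarene is the retron of oxidative demethylation to quinone 20 followed by reduction, so the end of the route needs neither acid nor base. This spares the tertiary allylic alcohol and the 2′-hydroxychalcone. Methyl ethers also survive every organometallic step before it.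

**19 ⇐ 16 + 17 (via 18).** The C6–C(=O) bond is cut. An aryl bromide at C6 is inert through the whole sequence, is present in the commercial starting material 1, and becomes aryllithium 18, which takes the whole cinnamoyl unit from Weinreb amide 17 in one step. An acetyl group carried from the start would interfere with the reduction and the organometallic steps.

**16 ⇐ 15 ⇐ 13 + 14.** The side chain is cut at C4′–CH3 (methyl addition to enone 15) and at C2′=C3′ (Wittig reaction of aldehyde 13 with stabilised ylide 14). Both steps are regiospecific and E-selective by construction, which an ene oxidation of a prenyl group is not. The forward steps must be non-basic, because 13 and 15 could open the pyran ring by β-elimination of the aryloxide.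

**13 ⇐ 12 ⇐ 11.** The aldehyde comes from dimethylamide 12. The C3=C4 bond of the pyran ring is cut by ring-closing metathesis, leading to open-chain amide 11 with a styrene on the arene and a propenyl group on C2. The methyl of that propenyl group leaves as propene.

**11 ⇐ 8 + 9 (via 10), the key cut.** The C2–C1′ bond is cut as a [3,3]-sigmatropic shift. The precursor is the secondary allylic alcohol 8, whose enol-ether carbon becomes C2. Against the neighbouring cut at O1–C2 (etherification of a tertiary centre), this cut makes the quaternary carbon by a concerted C–C bond formation whose sense is fixed by a secondary carbinol. Alcohol 8 has one easily set stereocentre and no quaternary carbon. The forward reaction has to run through one chair transition state without ionisation.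

**8 ⇐ 7 ⇐ 5 + 6.** The carbinol C–H bond comes from catalyst-controlled reduction of enone 7 (methyl against alkenyl, a large size difference). The aryl–O–C(vinyl) bond comes from conjugate addition of phenol 5 to pent-3-yn-2-one 6, which should settle at the E vinylogous ester.

**5 ⇐ 4 ⇐ 3 ⇐ 1.** The vinyl group comes from salicylaldehyde 4, the formyl group from ortho-formylation of phenol 3 at its only free ortho position, and 3 from commercial aldehyde 1 by Baeyer–Villiger oxidation via formate 2. All three oxygens of the arene and the bromine are then in place.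

## Roads not taken

**Alternative 1:** The most obvious route cuts O1–C2 and C4–C4a together. A 2,4-dihydroxyacetophenone with a protected 5-oxygen would be condensed with citral (Knoevenagel condensation, then oxa-6π-electrocyclisation) to racemic chromene A1. The chalcone would follow by aldol condensation, and the prenyl terminus would be oxidised by a Schenck ene reaction to hydroperoxide A2, which is then reduced. The route is short, but the electrocyclisation passes through a planar dienone with no element of stereocontrol, so the single enantiomer would need a resolution. The ene reaction gives A2 together with its secondary regioisomer A3, and singlet oxygen can also attack the electron-rich chromene double bond. The chosen plan sets C2 by a stereospecific step and builds the side chain at the right oxidation level.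

**Alternative 2:** Cut O1–C2 at the stereocentre and C3=C4. Phenol 5 would be O-alkylated at the tertiary terminus of a linalyl-type π-allyl palladium complex (asymmetric allylic etherification) to give tertiary aryl ether A4. Ring-closing metathesis would give chromene A5, and the prenyl end would then be oxidised. Here the configuration depends on a catalyst distinguishing CH3 from CH2R at a tertiary centre, with a 2,6-disubstituted phenol as nucleophile and a branched/linear choice on top. The unselective terminal oxidation of alternative 1 remains, now next to the chromene alkene. In the chosen plan the catalyst only has to distinguish methyl from alkenyl at a ketone, and a concerted shift passes that on to C2.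

**Alternative 3:** The same [3,3] logic with the ring made first. Chromone A6 would be reduced enantioselectively at C4 to chromenol A7 and acetylated to A8. An Ireland–Claisen rearrangement across the pyran ring would give acid A9 directly, with no metathesis and no vinyl group on the arene. However, A7 and A8 are covalent derivatives of a benzopyrylium ion. Heterolysis of the C4–O bond gives an aromatic cation, which erases the C4 configuration and opens paths to C2-attack products and the 2-methylene tautomer. No dependable enantioselective 1,2-reduction of the vinylogous ester carbonyl of A6 is at hand. The open-chain version chosen keeps the same bond construction, but ionisation of its carbinol would give only a non-aromatic aryloxyallyl cation. The price is one metathesis step.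

Key step: step 6

Assumption: compounds 1, 6, 9, 14 and 17 and all reagents are taken as commercial; the configuration at C2 read from the SMILES is S.

## Steps

Step 1
Reactants: 1 4-bromo-2,5-dimethoxybenzaldehyde
Product: 3 4-bromo-2,5-dimethoxyphenol, via 4-bromo-2,5-dimethoxyphenyl formate 2 (not isolated)
Conditions: mCPBA (1.3 equiv), CH2Cl2, 0 °C to rt; then K2CO3 (0.2 equiv), MeOH, rt
Reagents that add atoms: mCPBA, OOC(=O)c1cccc(Cl)c1
Why: Baeyer–Villiger (Dakin-type) oxidation; the electron-rich aryl group migrates to give formate 2, which base-catalysed methanolysis cleaves; the bromide and methyl ethers are inert.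

Step 2
Reactants: 3 4-bromo-2,5-dimethoxyphenol
Product: 4 5-bromo-2-hydroxy-3,6-dimethoxybenzaldehyde
Conditions: MgCl2 (2 equiv), Et3N (4 equiv), (CH2O)n (6 equiv), MeCN, reflux; aq. HCl work-up
Reagents that add atoms: paraformaldehyde (as formaldehyde), C=O
Why: Magnesium-phenoxide-directed ortho-formylation (Casnati–Skattebøl type); the phenol has only one free ortho position (the future C4a) and its para position is blocked by bromine; a second formaldehyde accepts the hydride.

Step 3
Reactants: 4 5-bromo-2-hydroxy-3,6-dimethoxybenzaldehyde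
Product: 5 4-bromo-2-ethenyl-3,6-dimethoxyphenol
Conditions: Ph3PCH3Br (2.5 equiv), KOtBu (2.5 equiv), THF, 0 °C to rt; used without storage
Reagents that add atoms: methyltriphenylphosphonium bromide, C[P+](c1ccccc1)(c1ccccc1)c1ccccc1.[Br-]
Why: Wittig methylenation; the excess ylide first deprotonates the phenol and the phenoxide aldehyde is then olefinated, as is usual for salicylaldehydes.

Step 4
Reactants: 5 4-bromo-2-ethenyl-3,6-dimethoxyphenol; 6 pent-3-yn-2-one
Product: 7 (3E)-4-(4-bromo-2-ethenyl-3,6-dimethoxyphenoxy)pent-3-en-2-one
Conditions: 6 (1.2 equiv), DABCO (0.2 equiv), K2CO3 (0.2 equiv), MeCN, 40 °C; purified to the single E isomer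
Reagents that add atoms: none
Why: Base-catalysed oxa-Michael addition of the phenoxide to the ynone; reversible addition should funnel the product to the more stable E vinylogous ester (aryloxy anti to acetyl), and this geometry matters because step 6 turns it into configuration.

Step 5
Reactants: 7 (3E)-4-(4-bromo-2-ethenyl-3,6-dimethoxyphenoxy)pent-3-en-2-one
Product: 8 (2S,3E)-4-(4-bromo-2-ethenyl-3,6-dimethoxyphenoxy)pent-3-en-2-ol
Conditions: (R)-Me-CBS (0.2 equiv), catecholborane (1.8 equiv), toluene, −78 to −40 °C; MeOH, then aq. NaOH work-up; Et3N-deactivated silica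
Reagents that add atoms: none
Why: Corey–Bakshi–Shibata reduction with the alkenyl group as the large and methyl as the small substituent, for which the (R)-catalyst is expected to give the (S)-carbinol; catecholborane at low temperature should leave the styrene alone, and the basic work-up protects the acid-labile γ-hydroxy enol ether.

Step 6
Reactants: 8 (2S,3E)-4-(4-bromo-2-ethenyl-3,6-dimethoxyphenoxy)pent-3-en-2-ol; 9 N,N-dimethylacetamide dimethyl acetal
Product: 11 (3S,4E)-3-(4-bromo-2-ethenyl-3,6-dimethoxyphenoxy)-N,N,3-trimethylhex-4-enamide, via 1-{[(2S,3E)-4-(4-bromo-2-ethenyl-3,6-dimethoxyphenoxy)pent-3-en-2-yl]oxy}-N,N-dimethylethen-1-amine 10 (not isolated)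
Conditions: 9 (4 equiv), BHT (cat.), toluene, 110 °C, MeOH distilled off
Reagents that add atoms: none
Why: Exchange of the alcohol of 8 into the amide acetal and loss of two methanol give ketene N,O-acetal 10, which undergoes a concerted suprafacial [3,3]-sigmatropic shift (Eschenmoser–Claisen rearrangement) that joins the ketene-acetal CH2 to the aryloxy-bearing alkene carbon and breaks the carbinol C–O bond. The closest known reaction type is the amide-acetal or ester-enolate Claisen rearrangement of cyclic enol ethers with an allylic oxygen (glycals), which delivers an acetic acid residue to the oxygen-bearing carbon, together with its use on trisubstituted allylic alcohols to make quaternary carbons. No ring is closed in this step; the pyran ring follows in step 7. The new quaternary centre is controlled by the (S)-carbinol through a chair transition state with the carbinol methyl pseudo-equatorial, because the pseudo-axial alternative would clash (allylic 1,3-strain) with the methyl that is cis to it on the enol-ether carbon; with the E enol ether this delivers the CH2 to the face that gives the S configuration and makes the new propenyl double bond E. The ketene-acetal terminus is an unsubstituted CH2, so no enolate geometry enters and the outcome rests only on the carbinol configuration and the alkene geometry fixed in steps 4 and 5. The step needs chair over boat and concerted shift over ionisation of the allylic C–O bond; the non-polar solvent and basic reagent disfavour ionisation, and the aryloxy donor on the bond-forming terminus should lower the barrier of the concerted path. BHT suppresses polymerisation of the styrene, and both ortho positions and the para position of the aryl ether in 11 are substituted, so no productive aromatic Claisen rearrangement is open to it at this temperature.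

Step 7
Reactants: 11 (3S,4E)-3-(4-bromo-2-ethenyl-3,6-dimethoxyphenoxy)-N,N,3-trimethylhex-4-enamide
Product: 12 2-[(2S)-6-bromo-5,8-dimethoxy-2-methyl-2H-chromen-2-yl]-N,N-dimethylacetamide
Conditions: Grubbs second-generation catalyst (5 mol%), CH2Cl2, 40 °C
Reagents that add atoms: none
Why: Ring-closing metathesis of the styrene with the propenyl group forms C3=C4 and expels the former carbinol carbon with its methyl as propene; a six-membered ring is the only closure available and the quaternary centre is not touched.

Step 8
Reactants: 12 2-[(2S)-6-bromo-5,8-dimethoxy-2-methyl-2H-chromen-2-yl]-N,N-dimethylacetamide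
Product: 13 2-[(2S)-6-bromo-5,8-dimethoxy-2-methyl-2H-chromen-2-yl]acetaldehyde
Conditions: Cp2Zr(H)Cl (1.5 equiv), THF, rt, 20 min; aq. NH4Cl; used directly
Reagents that add atoms: none
Why: Schwartz reagent reduces tertiary amides to aldehydes through a stable zirconated hemiaminal that collapses only on work-up, so no over-reduction is expected and the internal ring alkene should react more slowly; the ammonium chloride wash removes dimethylamine before it can trigger β-elimination of the aryloxide.

Step 9
Reactants: 13 2-[(2S)-6-bromo-5,8-dimethoxy-2-methyl-2H-chromen-2-yl]acetaldehyde; 14 1-(triphenyl-λ5-phosphanylidene)propan-2-one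
Product: 15 (3E)-5-[(2S)-6-bromo-5,8-dimethoxy-2-methyl-2H-chromen-2-yl]pent-3-en-2-one
Conditions: 14 (1.5 equiv), CH2Cl2, 40 °C
Reagents that add atoms: none
Why: Wittig reaction with a stabilised ylide, which is E-selective and essentially non-basic, so the β-aryloxy aldehyde is olefinated without retro-oxa-Michael opening of the pyran ring.

Step 10
Reactants: 15 (3E)-5-[(2S)-6-bromo-5,8-dimethoxy-2-methyl-2H-chromen-2-yl]pent-3-en-2-one
Product: 16 (3E)-5-[(2S)-6-bromo-5,8-dimethoxy-2-methyl-2H-chromen-2-yl]-2-methylpent-3-en-2-ol
Conditions: MeMgBr (1.5 equiv), CeCl3 (1.5 equiv), THF, −78 °C; aq. NH4Cl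
Reagents that add atoms: methylmagnesium bromide, C[Mg]Br
Why: Organocerium 1,2-addition to the methyl ketone; the weakly basic reagent should suppress γ-deprotonation (vinylogous elimination of the aryloxide) and conjugate addition, and the aryl bromide is inert at −78 °C.

Step 11
Reactants: 16 (3E)-5-[(2S)-6-bromo-5,8-dimethoxy-2-methyl-2H-chromen-2-yl]-2-methylpent-3-en-2-ol; 17 (2E)-N-methoxy-N-methyl-3-phenylprop-2-enamide
Product: 19 (2E)-1-[(2S)-2-[(2E)-4-hydroxy-4-methylpent-2-en-1-yl]-5,8-dimethoxy-2-methyl-2H-chromen-6-yl]-3-phenylprop-2-en-1-one, via lithium (3E)-5-[(2S)-6-lithio-5,8-dimethoxy-2-methyl-2H-chromen-2-yl]-2-methylpent-3-en-2-olate 18 (not isolated)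
Conditions: n-BuLi (2.1 equiv), THF, −78 °C; then 17 (1.3 equiv), −78 to −20 °C; aq. NH4Cl
Reagents that add atoms: none
Why: The first equivalent of n-BuLi deprotonates the alcohol and the second performs bromine–lithium exchange to give 18, which is stabilised by the ortho methoxy group; acylation by the Weinreb amide stops at the chelated tetrahedral adduct, so the enone is released only on work-up.

Step 12
Reactants: 19 (2E)-1-[(2S)-2-[(2E)-4-hydroxy-4-methylpent-2-en-1-yl]-5,8-dimethoxy-2-methyl-2H-chromen-6-yl]-3-phenylprop-2-en-1-one
Product: 21 (2E)-1-[(2S)-5,8-dihydroxy-2-[(2E)-4-hydroxy-4-methylpent-2-en-1-yl]-2-methyl-2H-chromen-6-yl]-3-phenylprop-2-en-1-one, via (2S)-2-[(2E)-4-hydroxy-4-methylpent-2-en-1-yl]-2-methyl-6-[(2E)-3-phenylprop-2-enoyl]-2H-chromene-5,8-dione 20 (not isolated)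
Conditions: CAN (2.5 equiv), MeCN/H2O, 0 °C, 10 min; then aq. Na2S2O4, EtOAc, rt, under Ar
Reagents that add atoms: water, O
Why: Ceric ammonium nitrate oxidative demethylation of the para-dimethoxyarene gives p-quinone 20 (its carbonyl oxygens come from water, and the C8a ether has no para oxygen partner and stays), and dithionite reduces 20 at once to the hydroquinone; the sequence is short, cold and free of strong acid or base, so the tertiary allylic alcohol, the chalcone and C2 should be unaffected.

## Compound list

1 | 4-bromo-2,5-dimethoxybenzaldehyde | O=Cc1cc(OC)c(Br)cc1OC | starting material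
2 | 4-bromo-2,5-dimethoxyphenyl formate | O=COc1cc(OC)c(Br)cc1OC | intermediate (not isolated)
3 | 4-bromo-2,5-dimethoxyphenol | Oc1cc(OC)c(Br)cc1OC | intermediate
4 | 5-bromo-2-hydroxy-3,6-dimethoxybenzaldehyde | O=Cc1c(O)c(OC)cc(Br)c1OC | intermediate
5 | 4-bromo-2-ethenyl-3,6-dimethoxyphenol | C=Cc1c(O)c(OC)cc(Br)c1OC | intermediate
6 | pent-3-yn-2-one | CC#CC(C)=O | starting material
7 | (3E)-4-(4-bromo-2-ethenyl-3,6-dimethoxyphenoxy)pent-3-en-2-one | CC(=O)/C=C(\C)Oc1c(OC)cc(Br)c(OC)c1C=C | intermediate
8 | (2S,3E)-4-(4-bromo-2-ethenyl-3,6-dimethoxyphenoxy)pent-3-en-2-ol | C[C@H](O)/C=C(\C)Oc1c(OC)cc(Br)c(OC)c1C=C | intermediate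
9 | N,N-dimethylacetamide dimethyl acetal (1,1-dimethoxy-N,N-dimethylethan-1-amine) | COC(C)(OC)N(C)C | starting material
10 | 1-{[(2S,3E)-4-(4-bromo-2-ethenyl-3,6-dimethoxyphenoxy)pent-3-en-2-yl]oxy}-N,N-dimethylethen-1-amine | C[C@H](OC(=C)N(C)C)/C=C(\C)Oc1c(OC)cc(Br)c(OC)c1C=C | intermediate (not isolated)
11 | (3S,4E)-3-(4-bromo-2-ethenyl-3,6-dimethoxyphenoxy)-N,N,3-trimethylhex-4-enamide | CN(C)C(=O)C[C@](C)(Oc1c(OC)cc(Br)c(OC)c1C=C)/C=C/C | intermediate
12 | 2-[(2S)-6-bromo-5,8-dimethoxy-2-methyl-2H-chromen-2-yl]-N,N-dimethylacetamide | CN(C)C(=O)C[C@@]1(C)C=Cc2c(OC)c(Br)cc(OC)c2O1 | intermediate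
13 | 2-[(2S)-6-bromo-5,8-dimethoxy-2-methyl-2H-chromen-2-yl]acetaldehyde | O=CC[C@@]1(C)C=Cc2c(OC)c(Br)cc(OC)c2O1 | intermediate
14 | 1-(triphenyl-λ5-phosphanylidene)propan-2-one | CC(=O)C=P(c1ccccc1)(c1ccccc1)c1ccccc1 | starting material
15 | (3E)-5-[(2S)-6-bromo-5,8-dimethoxy-2-methyl-2H-chromen-2-yl]pent-3-en-2-one | CC(=O)/C=C/C[C@@]1(C)C=Cc2c(OC)c(Br)cc(OC)c2O1 | intermediate
16 | (3E)-5-[(2S)-6-bromo-5,8-dimethoxy-2-methyl-2H-chromen-2-yl]-2-methylpent-3-en-2-ol | CC(C)(O)/C=C/C[C@@]1(C)C=Cc2c(OC)c(Br)cc(OC)c2O1 | intermediate
17 | (2E)-N-methoxy-N-methyl-3-phenylprop-2-enamide | CON(C)C(=O)/C=C/c1ccccc1 | starting material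
18 | lithium (3E)-5-[(2S)-6-lithio-5,8-dimethoxy-2-methyl-2H-chromen-2-yl]-2-methylpent-3-en-2-olate | [Li]OC(C)(C)/C=C/C[C@@]1(C)C=Cc2c(OC)c([Li])cc(OC)c2O1 | intermediate (not isolated)
19 | (2E)-1-[(2S)-2-[(2E)-4-hydroxy-4-methylpent-2-en-1-yl]-5,8-dimethoxy-2-methyl-2H-chromen-6-yl]-3-phenylprop-2-en-1-one | CC(C)(O)/C=C/C[C@@]1(C)C=Cc2c(OC)c(C(=O)/C=C/c3ccccc3)cc(OC)c2O1 | intermediate
20 | (2S)-2-[(2E)-4-hydroxy-4-methylpent-2-en-1-yl]-2-methyl-6-[(2E)-3-phenylprop-2-enoyl]-2H-chromene-5,8-dione | CC(C)(O)/C=C/C[C@@]1(C)C=CC2=C(O1)C(=O)C=C(C(=O)/C=C/c1ccccc1)C2=O | intermediate (not isolated)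
21 | (2E)-1-[(2S)-5,8-dihydroxy-2-[(2E)-4-hydroxy-4-methylpent-2-en-1-yl]-2-methyl-2H-chromen-6-yl]-3-phenylprop-2-en-1-one | CC(C)(O)/C=C/C[C@@]1(C)C=Cc2c(O)c(C(=O)/C=C/c3ccccc3)cc(O)c2O1 | target

## Step count and least certain steps

Total step count: 12. Longest linear sequence: 12 steps (from 1); the route is linear, with 6, 9, 14 and 17 entering as commercial partners.

**Step 6 (key step).** Ionisation of the allylic C–O bond, which is assisted by the enol ether, may compete with the concerted shift at 110 °C. That would erode the transfer of configuration or lead to elimination to a diene; the styrene may also polymerise on long heating. Fallback, from 8 back to 11: the alcohol is acetylated (Ac2O, Et3N, DMAP) to (2S,3E)-4-(4-bromo-2-ethenyl-3,6-dimethoxyphenoxy)pent-3-en-2-yl acetate F1. The ester is enolised and silylated at −78 °C (LDA, TMSCl/Et3N, THF) and left to rearrange on warming to room temperature (Ireland–Claisen rearrangement through the same chair), which gives (3S,4E)-3-(4-bromo-2-ethenyl-3,6-dimethoxyphenoxy)-3-methylhex-4-enoic acid F2 after hydrolytic work-up. Coupling of F2 with dimethylamine (EDC, HOBt) returns to 11.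

**Step 5.** The carbonyl of the vinylogous ester is deactivated, so the reduction may be slow and the facial selectivity lower than for a simple enone; slow reduction would also give hydroboration of the styrene time to compete. Fallback, from 7 back to 8: Luche reduction (NaBH4, CeCl3, MeOH) gives racemic (3E)-4-(4-bromo-2-ethenyl-3,6-dimethoxyphenoxy)pent-3-en-2-ol F3. Lipase-catalysed acylation (immobilised Candida antarctica lipase B, vinyl acetate, MTBE) should acylate the R enantiomer to (2R,3E)-4-(4-bromo-2-ethenyl-3,6-dimethoxyphenoxy)pent-3-en-2-yl acetate F4 and leave the S alcohol, which is 8, at the cost of half the material.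

**Step 4.** Addition of the 2,6-disubstituted phenoxide to the β-methyl ynone may be slow, and equilibration to the E isomer may be incomplete; any Z isomer carried forward would end as the wrong enantiomer at C2. Fallback, from 5 back to 7: acetylacetone is converted into its enol tosylate (2E)-4-oxopent-2-en-2-yl 4-methylbenzenesulfonate F5 (TsCl, Et3N). Phenol 5 displaces the tosylate by addition–elimination (K2CO3, DMF), a substitution at a vinylogous acyl carbon that should again end at the thermodynamic E ether 7, which is separated from any Z isomer before step 5.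

**Step 11.** The aryllithium may be quenched by proton transfer, or may add in the conjugate sense to the cinnamoyl amide, and residual n-BuLi may attack 17. Fallback, from 16 back to 19: Stille coupling of 16 with tributyl(1-ethoxyvinyl)stannane (Pd(PPh3)4, toluene, 90 °C) gives (3E)-5-[(2S)-6-(1-ethoxyethenyl)-5,8-dimethoxy-2-methyl-2H-chromen-2-yl]-2-methylpent-3-en-2-ol F6. Brief hydrolysis on oxalic-acid-doped silica gives methyl ketone 1-[(2S)-2-[(2E)-4-hydroxy-4-methylpent-2-en-1-yl]-5,8-dimethoxy-2-methyl-2H-chromen-6-yl]ethan-1-one F7. Claisen–Schmidt condensation of F7 with benzaldehyde (KOH, EtOH) then gives 19.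

**Step 12.** The oxidation may not stop cleanly at the quinone. The acyl quinone is a strong acceptor and may add water or the side-chain hydroxyl before it is reduced, and the acidic cerium medium may ionise the tertiary allylic alcohol. Fallback, from 16 to 21: the oxidation is moved to the bromide, where no enone is present. CAN then dithionite convert 16 through (2S)-6-bromo-2-[(2E)-4-hydroxy-4-methylpent-2-en-1-yl]-2-methyl-2H-chromene-5,8-dione F8 into (2S)-6-bromo-2-[(2E)-4-hydroxy-4-methylpent-2-en-1-yl]-2-methyl-2H-chromene-5,8-diol F9. The two phenols are protected (MOMCl, iPr2NEt, 0 °C) as (3E)-5-[(2S)-6-bromo-5,8-bis(methoxymethoxy)-2-methyl-2H-chromen-2-yl]-2-methylpent-3-en-2-ol F10. Bromine–lithium exchange and acylation with 17 as in step 11 give (2E)-1-[(2S)-2-[(2E)-4-hydroxy-4-methylpent-2-en-1-yl]-5,8-bis(methoxymethoxy)-2-methyl-2H-chromen-6-yl]-3-phenylprop-2-en-1-one F11. Non-acidic removal of the aryl MOM groups (TMSOTf, 2,2′-bipyridyl, CH2Cl2, 0 °C; then water) gives 21.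

## Further compounds

F1 | step 6 | (2S,3E)-4-(4-bromo-2-ethenyl-3,6-dimethoxyphenoxy)pent-3-en-2-yl acetate | C[C@H](OC(C)=O)/C=C(\C)Oc1c(OC)cc(Br)c(OC)c1C=C
F2 | step 6 | (3S,4E)-3-(4-bromo-2-ethenyl-3,6-dimethoxyphenoxy)-3-methylhex-4-enoic acid | OC(=O)C[C@](C)(Oc1c(OC)cc(Br)c(OC)c1C=C)/C=C/C
F3 | step 5 | racemic (3E)-4-(4-bromo-2-ethenyl-3,6-dimethoxyphenoxy)pent-3-en-2-ol | CC(O)/C=C(\C)Oc1c(OC)cc(Br)c(OC)c1C=C
F4 | step 5 | (2R,3E)-4-(4-bromo-2-ethenyl-3,6-dimethoxyphenoxy)pent-3-en-2-yl acetate | C[C@@H](OC(C)=O)/C=C(\C)Oc1c(OC)cc(Br)c(OC)c1C=C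
F5 | step 4 | (2E)-4-oxopent-2-en-2-yl 4-methylbenzenesulfonate | CC(=O)/C=C(\C)OS(=O)(=O)c1ccc(C)cc1
F6 | step 11 | (3E)-5-[(2S)-6-(1-ethoxyethenyl)-5,8-dimethoxy-2-methyl-2H-chromen-2-yl]-2-methylpent-3-en-2-ol | CC(C)(O)/C=C/C[C@@]1(C)C=Cc2c(OC)c(C(=C)OCC)cc(OC)c2O1
F7 | step 11 | 1-[(2S)-2-[(2E)-4-hydroxy-4-methylpent-2-en-1-yl]-5,8-dimethoxy-2-methyl-2H-chromen-6-yl]ethan-1-one | CC(C)(O)/C=C/C[C@@]1(C)C=Cc2c(OC)c(C(C)=O)cc(OC)c2O1
F8 | step 12 | (2S)-6-bromo-2-[(2E)-4-hydroxy-4-methylpent-2-en-1-yl]-2-methyl-2H-chromene-5,8-dione | CC(C)(O)/C=C/C[C@@]1(C)C=CC2=C(O1)C(=O)C=C(Br)C2=O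
F9 | step 12 | (2S)-6-bromo-2-[(2E)-4-hydroxy-4-methylpent-2-en-1-yl]-2-methyl-2H-chromene-5,8-diol | CC(C)(O)/C=C/C[C@@]1(C)C=Cc2c(O)c(Br)cc(O)c2O1
F10 | step 12 | (3E)-5-[(2S)-6-bromo-5,8-bis(methoxymethoxy)-2-methyl-2H-chromen-2-yl]-2-methylpent-3-en-2-ol | CC(C)(O)/C=C/C[C@@]1(C)C=Cc2c(OCOC)c(Br)cc(OCOC)c2O1
F11 | step 12 | (2E)-1-[(2S)-2-[(2E)-4-hydroxy-4-methylpent-2-en-1-yl]-5,8-bis(methoxymethoxy)-2-methyl-2H-chromen-6-yl]-3-phenylprop-2-en-1-one | CC(C)(O)/C=C/C[C@@]1(C)C=Cc2c(OCOC)c(C(=O)/C=C/c3ccccc3)cc(OCOC)c2O1
A1 | alternative 1 | racemic 1-[5-hydroxy-8-(methoxymethoxy)-2-methyl-2-(4-methylpent-3-en-1-yl)-2H-chromen-6-yl]ethan-1-one | CC(=O)c1cc(OCOC)c2OC(C)(CCC=C(C)C)C=Cc2c1O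
A2 | alternative 1 | racemic 1-[2-[(2E)-4-hydroperoxy-4-methylpent-2-en-1-yl]-5-hydroxy-8-(methoxymethoxy)-2-methyl-2H-chromen-6-yl]ethan-1-one | CC(=O)c1cc(OCOC)c2OC(C)(C/C=C/C(C)(C)OO)C=Cc2c1O
A3 | alternative 1 | 1-[2-(3-hydroperoxy-4-methylpent-4-en-1-yl)-5-hydroxy-8-(methoxymethoxy)-2-methyl-2H-chromen-6-yl]ethan-1-one (mixture of stereoisomers) | CC(=O)c1cc(OCOC)c2OC(C)(CCC(OO)C(C)=C)C=Cc2c1O
A4 | alternative 2 | 1-bromo-4-{[(3S)-3,7-dimethylocta-1,6-dien-3-yl]oxy}-3-ethenyl-2,5-dimethoxybenzene | C=C[C@](C)(CCC=C(C)C)Oc1c(OC)cc(Br)c(OC)c1C=C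
A5 | alternative 2 | (2S)-6-bromo-5,8-dimethoxy-2-methyl-2-(4-methylpent-3-en-1-yl)-2H-chromene | CC(C)=CCC[C@@]1(C)C=Cc2c(OC)c(Br)cc(OC)c2O1
A6 | alternative 3 | 6-bromo-5,8-dimethoxy-2-methyl-4H-chromen-4-one | Cc1cc(=O)c2c(OC)c(Br)cc(OC)c2o1
A7 | alternative 3 | (4R)-6-bromo-5,8-dimethoxy-2-methyl-4H-chromen-4-ol | CC1=C[C@@H](O)c2c(OC)c(Br)cc(OC)c2O1
A8 | alternative 3 | (4R)-6-bromo-5,8-dimethoxy-2-methyl-4H-chromen-4-yl acetate | CC1=C[C@@H](OC(C)=O)c2c(OC)c(Br)cc(OC)c2O1
A9 | alternative 3 | 2-[(2S)-6-bromo-5,8-dimethoxy-2-methyl-2H-chromen-2-yl]acetic acid | OC(=O)C[C@@]1(C)C=Cc2c(OC)c(Br)cc(OC)c2O1
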